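Everything rests on taking ring A apart at C8a–C8, C7–C6 and C8a–C4a. In one operation, irradiation of 4-methoxy-6-methyl-2-pyranone with a silyl ynol ether should build the whole pentasubstituted ring as an ortho-hydroxyacetophenone. The step exploits the pattern of ring A itself: three different oxygens on C5, C7 and C8a around the C8 side chain, which arrive as OMe (pyranone C4), O-silyl (alkyne) and free OH (ketene carbonyl), with the acetyl group on C4a ready to become C4/C3 of ring C. The precursor is an (R)-triisopropylsilyl ynol ether cut from (R)-limonene, carrying C1'', C2'', the isopropenyl group and the triethylsilyl-protected tertiary carbinol. Chromone annulation, asymmetric arylation at C2 and desilylation follow.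

Key step: step 7

Remark: R* below stands for the side chain (2R)-5-methyl-2-(prop-1-en-2-yl)-5-(triethylsilyloxy)hexyl.
Remark: (R)-limonene maps onto C2''(R) of the target and the planned C2 configuration is (S); no structure needed to be changed.
Remark: the open-chain ketene from the pyranone has the ketene carbon and the acetyl group on the same side of its C=C bond; because that bond also carries the methoxy group, this geometry is (E) by the sequence rule and is named so.
Remark: the hand of the diene ligand in step 11 is assigned by analogy with cyclic enones and would be confirmed on 5,7-dimethoxychromone; both enantiomers of the ligand are accessible.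

Step 1
Reactants: 1 (R)-(+)-limonene
Product: 2 (4R)-limonene 1,2-oxide (cis/trans mixture at the epoxide)
Conditions: mCPBA (1.0 equiv), CH2Cl2, 0 °C
Reagents that add atoms: meta-chloroperoxybenzoic acid, O=C(OO)c1cccc(Cl)c1
Why: Prilezhaev epoxidation: the trisubstituted ring alkene is far more nucleophilic than the 1,1-disubstituted isopropenyl group, so one equivalent of peracid at 0 °C should epoxidise it selectively, and the cis/trans ratio is irrelevant because both new centres are destroyed in step 2 while C4 (the later C2'') is untouched.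

Step 2
Reactants: 2 (4R)-limonene 1,2-oxide
Product: 4 (3R)-6-oxo-3-(prop-1-en-2-yl)heptanal, via limonene-1,2-diol 3 (not isolated)
Conditions: H5IO6 (1.2 equiv), THF/H2O, 0 °C → rt
Reagents that add atoms: water, O
Why: Acid-promoted hydrolysis of the epoxide and Malaprade glycol cleavage run in one pot and cut the ring between its two oxygenated carbons to the methyl ketone and the aldehyde; the stereocentre is β to the aldehyde and γ to the ketone, so it cannot epimerise by enolisation, and the isopropenyl group is inert to periodic acid.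

Step 3
Reactants: 4 (3R)-6-oxo-3-(prop-1-en-2-yl)heptanal
Product: 5 (5R)-8,8-dibromo-5-(prop-1-en-2-yl)oct-7-en-2-one
Conditions: PPh3, CBr4, Zn, CH2Cl2, rt (ylide preformed); then 4, 0 °C
Reagents that add atoms: carbon tetrabromide, BrC(Br)(Br)Br
Why: Corey–Fuchs dibromoolefination: the non-basic ylide Ph3P=CBr2, preformed with zinc so that no Ph3PBr2 or HBr is present, should react with the aldehyde much faster than with the methyl ketone and leave the aldol-prone ketoaldehyde and the isopropenyl group intact.

Step 4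
Reactants: 5 (5R)-8,8-dibromo-5-(prop-1-en-2-yl)oct-7-en-2-one
Product: 6 (5R)-8,8-dibromo-2-methyl-5-(prop-1-en-2-yl)oct-7-en-2-ol
Conditions: MeMgBr (1.2 equiv), THF, −78 °C; aq. NH4Cl
Reagents that add atoms: methylmagnesium bromide, C[Mg]Br
Why: Grignard addition to the methyl ketone at −78 °C, where the 1,1-dibromoalkene undergoes no halogen–magnesium exchange; the new carbinol carbon (C5'') bears two methyl groups, so no stereocentre arises.

Step 5
Reactants: 6 (5R)-8,8-dibromo-2-methyl-5-(prop-1-en-2-yl)oct-7-en-2-ol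
Product: 7 [(5R)-8,8-dibromo-2-methyl-5-(prop-1-en-2-yl)oct-7-en-2-yl]oxy(triethyl)silane
Conditions: TESOTf (1.3 equiv), 2,6-lutidine, CH2Cl2, −78 → 0 °C
Reagents that add atoms: triethylsilyl trifluoromethanesulfonate, CC[Si](CC)(CC)OS(=O)(=O)C(F)(F)F
Why: Silyl triflate/lutidine silylation is the standard method for hindered tertiary alcohols; the triethylsilyl ether masks the hydroxyl against the organolithiums of step 6 and against ketene addition in step 7, and falls to fluoride in step 12 together with the aryl silyl ethers.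

Step 6
Reactants: 7 [(5R)-8,8-dibromo-2-methyl-5-(prop-1-en-2-yl)oct-7-en-2-yl]oxy(triethyl)silane
Product: 10 triethyl{[(5R)-2-methyl-5-(prop-1-en-2-yl)-8-(triisopropylsilyloxy)oct-7-yn-2-yl]oxy}silane (the (R)-silyl ynol ether), via lithium acetylide 8 (not isolated), via lithium ynolate 9 (not isolated)
Conditions: n-BuLi (2.1 equiv), THF, −78 °C; LiOOt-Bu [t-BuOOH, LiN(SiMe3)2], −78 → 0 °C; TIPSOTf, −78 °C → rt
Reagents that add atoms: tert-butyl hydroperoxide (as its lithium salt), CC(C)(C)OO; triisopropylsilyl trifluoromethanesulfonate, CC(C)[Si](OS(=O)(=O)C(F)(F)F)(C(C)C)C(C)C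
Why: The second stage of the Corey–Fuchs sequence (Br/Li exchange, Fritsch–Buttenberg–Wiechell-type 1,2-shift, deprotonation) gives acetylide 8, electrophilic oxygen transfer from lithium tert-butyl peroxide oxidises it to ynolate 9, and the bulky silyl triflate should silylate on oxygen to the chromatographically stable triisopropylsilyl ynol ether.

Step 7
Reactants: 10 the (R)-silyl ynol ether; 11 4-methoxy-6-methyl-2H-pyran-2-one
Product: 16 1-[2-hydroxy-6-methoxy-3-R*-4-(triisopropylsilyloxy)phenyl]ethan-1-one, via acylvinylketene 12 (not isolated), via vinylcyclobutenone 13 (not isolated), via dienylketene 14 (not isolated), via cyclohexadienone 15 (not isolated)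
Conditions: 11 (2.5 equiv), hν (300 nm, Pyrex), degassed PhMe (0.5 M in 10), 20 °C; then 80 °C in the dark
Reagents that add atoms: none
Why: Proposed new method: light opens the O1–C2 bond of 11 electrocyclically to the cisoid acylvinylketene 12 (reclosure only returns 11), the nucleophilic alkyl-bearing carbon of 10 attacks the ketene carbon in its plane and [2+2] closure gives vinylcyclobutenone 13, whose 4π opening gives dienylketene 14, 6π electrocyclization gives dienone 15 and enolisation gives phenol 16. The closest known reaction type is the Danheiser benzannulation of vinylketenes with siloxyalkynes, including its variant in which the vinylketene is made by light through a Wolff rearrangement, combined with the known photochemical opening of 2-pyranones to ketenes that nucleophiles trap. Ring A is closed by disrotatory 6π electrocyclization of 14 (C8a–C4a), after C8a–C8 and C7–C6 were made in the [2+2] event. No stereocentre is created, since C2'' is a spectator and the sp3 carbons of 13 and 15 vanish on aromatisation. The step needs regioselectivity (alkyl-bearing alkyne carbon to C8a and not to C6) and periselectivity ([2+2] across the ketene C=C and not [4+2] through C8a and C4a or addition to the acetyl C=O); the strong polarisation of the ynol ether and the in-plane electrophilicity of the ketene carbon should secure the first, and closure at the α-carbon, as in every vinylketene–heteroalkyne annulation, with C4a hindered by its acetyl group, should secure the second.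

Step 8
Reactants: 16 1-[2-hydroxy-6-methoxy-3-R*-4-(triisopropylsilyloxy)phenyl]ethan-1-one
Product: 18 5-methoxy-8-R*-7-(triisopropylsilyloxy)-4H-chromen-4-one, via enaminone 17 (not isolated)
Conditions: Me2NCH(OMe)2, PhMe, 90 °C; concentrate; AcOH/CH2Cl2 (1:4), 40 °C
Reagents that add atoms: N,N-dimethylformamide dimethyl acetal, COC(OC)N(C)C
Why: Enaminone route to chromones: the acetyl methyl condenses with the amide acetal, and mild acid then induces conjugate addition of the only free phenol (C8a–OH) and loss of dimethylamine, closing ring C under conditions too mild to cleave the silyl ethers or protonate the isopropenyl group.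

Step 9
Reactants: 19 4-bromoresorcinol
Product: 20 1-bromo-2,4-bis(tert-butyldimethylsilyloxy)benzene
Conditions: TBSCl (2.4 equiv), imidazole, DMF, rt
Reagents that add atoms: tert-butyldimethylsilyl chloride, CC(C)(C)[Si](C)(C)Cl
Why: Imidazole-promoted silylation of both phenols; the tert-butyldimethylsilyl group is small enough at the ortho position for the later transmetalation and is removed by fluoride with the other silyl groups.

Step 10
Reactants: 20 1-bromo-2,4-bis(tert-butyldimethylsilyloxy)benzene
Product: 23 [2,4-bis(tert-butyldimethylsilyloxy)phenyl]boronic acid, via aryllithium 21 (not isolated), via lithium aryltriisopropoxyborate 22 (not isolated)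
Conditions: B(Oi-Pr)3 (1.5 equiv), then n-BuLi (1.1 equiv) added last, THF/PhMe, −78 °C; aq. NH4Cl, 0 °C
Reagents that add atoms: triisopropyl borate, CC(C)OB(OC(C)C)OC(C)C; water, O
Why: Bromine–lithium exchange under in situ quench conditions: aryllithium 21 is captured by the borate as it forms, faster than the shift of the ortho silyl group from oxygen to carbon (retro-Brook rearrangement), and buffered hydrolysis of ate complex 22 should give the boronic acid without desilylation.

Step 11
Reactants: 18 5-methoxy-8-R*-7-(triisopropylsilyloxy)-4H-chromen-4-one; 23 [2,4-bis(tert-butyldimethylsilyloxy)phenyl]boronic acid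
Product: 24 (2S)-2-[2,4-bis(tert-butyldimethylsilyloxy)phenyl]-5-methoxy-8-R*-7-(triisopropylsilyloxy)chroman-4-one
Conditions: [RhCl(C2H4)2]2 (2.5 mol %), (1S,4S)-2,5-diphenylbicyclo[2.2.2]octa-2,5-diene (5.5 mol %), 23 (3 equiv), KOH (0.2 equiv), dioxane/H2O 10:1, 40 °C
Reagents that add atoms: none
Why: Hayashi–Miyaura asymmetric 1,4-addition: transmetalation gives an aryl complex of monovalent rhodium, the chromone C2=C3 bond inserts and the oxa-π-allyl species is hydrolysed; the C2-symmetric diene leaves only the Re face of C2 open, so the new stereocentre C2 is set (S) under catalyst control, the remote C2'' centre exerting no influence.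

Step 12
Reactants: 24 (2S)-2-[2,4-bis(tert-butyldimethylsilyloxy)phenyl]-5-methoxy-8-R*-7-(triisopropylsilyloxy)chroman-4-one
Product: 25 (2S)-2-(2,4-dihydroxyphenyl)-7-hydroxy-8-[(2R)-5-hydroxy-5-methyl-2-(prop-1-en-2-yl)hexyl]-5-methoxychroman-4-one (CID44563198)
Conditions: TBAF (6 equiv), AcOH (6 equiv), THF, 0 °C → rt
Reagents that add atoms: none
Why: Fluoride cleaves all four Si–O bonds (three aryl silyl ethers and the tertiary triethylsilyl ether), and the acetic acid buffer keeps the phenols protonated, which suppresses base-induced opening of ring C to the chalcone (retro-oxa-Michael reaction) and so protects the C2 configuration.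

Compound list
1 | (R)-(+)-limonene | CC1=CC[C@@H](CC1)C(C)=C | starting material
2 | (4R)-limonene 1,2-oxide, cis/trans mixture | CC12OC1C[C@@H](CC2)C(C)=C | intermediate
3 | (4R)-1-methyl-4-(prop-1-en-2-yl)cyclohexane-1,2-diol (not isolated) | CC1(O)C(O)C[C@@H](CC1)C(C)=C | intermediate
4 | (3R)-6-oxo-3-(prop-1-en-2-yl)heptanal | O=CC[C@@H](CCC(C)=O)C(C)=C | intermediate
5 | (5R)-8,8-dibromo-5-(prop-1-en-2-yl)oct-7-en-2-one | BrC(Br)=CC[C@@H](CCC(C)=O)C(C)=C | intermediate
6 | (5R)-8,8-dibromo-2-methyl-5-(prop-1-en-2-yl)oct-7-en-2-ol | BrC(Br)=CC[C@@H](CCC(C)(C)O)C(C)=C | intermediate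
7 | [(5R)-8,8-dibromo-2-methyl-5-(prop-1-en-2-yl)oct-7-en-2-yl]oxy(triethyl)silane | BrC(Br)=CC[C@@H](CCC(C)(C)O[Si](CC)(CC)CC)C(C)=C | intermediate
8 | lithium (4R)-7-methyl-4-(prop-1-en-2-yl)-7-(triethylsilyloxy)oct-1-yn-1-ide (not isolated) | [Li]C#CC[C@@H](CCC(C)(C)O[Si](CC)(CC)CC)C(C)=C | intermediate
9 | lithium (4R)-7-methyl-4-(prop-1-en-2-yl)-7-(triethylsilyloxy)oct-1-yn-1-olate (not isolated) | [Li]OC#CC[C@@H](CCC(C)(C)O[Si](CC)(CC)CC)C(C)=C | intermediate
10 | triethyl{[(5R)-2-methyl-5-(prop-1-en-2-yl)-8-(triisopropylsilyloxy)oct-7-yn-2-yl]oxy}silane | C=C(C)[C@H](CCC(C)(C)O[Si](CC)(CC)CC)CC#CO[Si](C(C)C)(C(C)C)C(C)C | intermediate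
11 | 4-methoxy-6-methyl-2H-pyran-2-one | COC1=CC(=O)OC(C)=C1 | starting material
12 | (3E)-3-methoxyhexa-1,3-diene-1,5-dione (not isolated) | O=C=C/C(OC)=C\C(C)=O | intermediate
13 | 4-[(1E)-1-methoxy-3-oxobut-1-enyl]-2-R*-3-(triisopropylsilyloxy)cyclobut-2-en-1-one (not isolated) | CC(=O)\C=C(OC)/C1C(=O)C(C[C@@H](CCC(C)(C)O[Si](CC)(CC)CC)C(C)=C)=C1O[Si](C(C)C)(C(C)C)C(C)C | intermediate
14 | (3E,5E)-5-methoxy-2-R*-3-(triisopropylsilyloxy)octa-1,3,5-triene-1,7-dione (not isolated) | O=C=C(C[C@@H](CCC(C)(C)O[Si](CC)(CC)CC)C(C)=C)/C(O[Si](C(C)C)(C(C)C)C(C)C)=C\C(OC)=C/C(C)=O | intermediate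
15 | 6-acetyl-5-methoxy-2-R*-3-(triisopropylsilyloxy)cyclohexa-2,4-dien-1-one (not isolated) | CC(=O)C1C(=O)C(C[C@@H](CCC(C)(C)O[Si](CC)(CC)CC)C(C)=C)=C(O[Si](C(C)C)(C(C)C)C(C)C)C=C1OC | intermediate
16 | 1-[2-hydroxy-6-methoxy-3-R*-4-(triisopropylsilyloxy)phenyl]ethan-1-one | C=C(C)[C@H](CCC(C)(C)O[Si](CC)(CC)CC)Cc1c(O[Si](C(C)C)(C(C)C)C(C)C)cc(OC)c(C(C)=O)c1O | intermediate
17 | (2E)-3-(dimethylamino)-1-[2-hydroxy-6-methoxy-3-R*-4-(triisopropylsilyloxy)phenyl]prop-2-en-1-one (not isolated) | C=C(C)[C@H](CCC(C)(C)O[Si](CC)(CC)CC)Cc1c(O[Si](C(C)C)(C(C)C)C(C)C)cc(OC)c(C(=O)/C=C/N(C)C)c1O | intermediate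
18 | 5-methoxy-8-R*-7-(triisopropylsilyloxy)-4H-chromen-4-one | C=C(C)[C@H](CCC(C)(C)O[Si](CC)(CC)CC)Cc1c(O[Si](C(C)C)(C(C)C)C(C)C)cc(OC)c2c1OC=CC2=O | intermediate
19 | 4-bromoresorcinol | Oc1ccc(Br)c(O)c1 | starting material
20 | 1-bromo-2,4-bis(tert-butyldimethylsilyloxy)benzene | Brc1ccc(O[Si](C)(C)C(C)(C)C)cc1O[Si](C)(C)C(C)(C)C | intermediate
21 | [2,4-bis(tert-butyldimethylsilyloxy)phenyl]lithium (not isolated) | [Li]c1ccc(O[Si](C)(C)C(C)(C)C)cc1O[Si](C)(C)C(C)(C)C | intermediate
22 | lithium [2,4-bis(tert-butyldimethylsilyloxy)phenyl]triisopropoxyborate (not isolated) | [Li+].CC(C)O[B-](OC(C)C)(OC(C)C)c1ccc(O[Si](C)(C)C(C)(C)C)cc1O[Si](C)(C)C(C)(C)C | intermediate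
23 | [2,4-bis(tert-butyldimethylsilyloxy)phenyl]boronic acid | OB(O)c1ccc(O[Si](C)(C)C(C)(C)C)cc1O[Si](C)(C)C(C)(C)C | intermediate
24 | (2S)-2-[2,4-bis(tert-butyldimethylsilyloxy)phenyl]-5-methoxy-8-R*-7-(triisopropylsilyloxy)chroman-4-one | C=C(C)[C@H](CCC(C)(C)O[Si](CC)(CC)CC)Cc1c(O[Si](C(C)C)(C(C)C)C(C)C)cc(OC)c2c1O[C@H](c1ccc(O[Si](C)(C)C(C)(C)C)cc1O[Si](C)(C)C(C)(C)C)CC2=O | intermediate
25 | (2S)-2-(2,4-dihydroxyphenyl)-7-hydroxy-8-[(2R)-5-hydroxy-5-methyl-2-(prop-1-en-2-yl)hexyl]-5-methoxychroman-4-one | C=C(C)[C@H](CCC(C)(C)O)Cc1c(O)cc(OC)c2c1O[C@H](c1ccc(O)cc1O)CC2=O | target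

Total step count: 12 (compounds not isolated are not counted as steps).
Longest linear sequence: 10 steps (steps 1–8, 11 and 12, from 1); the boronic acid branch (steps 9 and 10) has 2 steps.

Steps most likely to fail

Step 7. Unimolecular reclosure of the ketene to the pyranone may outrun its bimolecular capture by the ynol ether; the pyranone may instead undergo valence isomerisation or photocycloaddition; or the ketene–alkyne adduct may close through the wrong terminus. The fallback uses the thermal, known way to the vinylketene and adds the acetyl group afterwards. It sets out from 10. Heating 10 in toluene at 80–110 °C with 3-methoxycyclobut-2-en-1-one F1 (from commercial cyclobutane-1,3-dione and TMSCHN2) is a thermal Danheiser benzannulation and should give 5-methoxy-2-R*-3-(triisopropylsilyloxy)phenol F2. Magnesium-mediated ortho-formylation (MgCl2, Et3N, paraformaldehyde, MeCN, reflux) at the only free ortho position should give 2-hydroxy-6-methoxy-3-R*-4-(triisopropylsilyloxy)benzaldehyde F3. MeMgBr (THF, −78 → 0 °C) should give the benzylic carbinol 2-(1-hydroxyethyl)-3-methoxy-6-R*-5-(triisopropylsilyloxy)phenol F4, and MnO2 (CH2Cl2, rt) oxidises it to the ketone, which brings the route back at 16.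

Step 11. Transmetalation of the ortho-silyloxy arylboron reagent may be slow, so that protodeboronation wins; the electron-rich 5,7-dioxygenated chromone may insert sluggishly; or facial control may erode. The fallback forms the C2–aryl bond by an aldol reaction and closes ring C by etherification. It sets out from 16. Commercial 2,4-dihydroxybenzaldehyde is silylated (TBSCl, imidazole, DMF) to 2,4-bis(tert-butyldimethylsilyloxy)benzaldehyde F5. The dianion of 16 (LiN(SiMe3)2, 2.2 equiv, THF, −78 °C) should add to F5 to give 3-[2,4-bis(tert-butyldimethylsilyloxy)phenyl]-3-hydroxy-1-[2-hydroxy-6-methoxy-3-R*-4-(triisopropylsilyloxy)phenyl]propan-1-one F6 as both carbinol epimers. Intramolecular Mitsunobu etherification (PPh3, DIAD, THF, 0 °C) should close ring C to 24 together with the (2R) epimer of 24 F7. The two are diastereomers because of C2'' and would be separated by preparative HPLC on a chiral phase, with F7 recycled by base-catalysed equilibration through the chalcone. The route is rejoined at 24.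

Step 10. The ortho silyl group may migrate from oxygen to carbon in the lithiated arene before boron capture, and desilylation or protodeboronation may occur during hydrolysis. The fallback avoids any aryl anion and sets out from 20. Miyaura borylation (B2pin2, PdCl2(dppf), KOAc, dioxane, 80 °C; oxidative addition of the aryl bromide to zerovalent palladium) should give 2-[2,4-bis(tert-butyldimethylsilyloxy)phenyl]-4,4,5,5-tetramethyl-1,3,2-dioxaborolane F8. F8 is used in place of 23 under the conditions of step 11, where the aqueous KOH hydrolyses it in situ, and the route is rejoined at 24.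

Further compounds
F1 | step 7 | 3-methoxycyclobut-2-en-1-one | COC1=CC(=O)C1
F2 | step 7 | 5-methoxy-2-R*-3-(triisopropylsilyloxy)phenol | C=C(C)[C@H](CCC(C)(C)O[Si](CC)(CC)CC)Cc1c(O)cc(OC)cc1O[Si](C(C)C)(C(C)C)C(C)C
F3 | step 7 | 2-hydroxy-6-methoxy-3-R*-4-(triisopropylsilyloxy)benzaldehyde | C=C(C)[C@H](CCC(C)(C)O[Si](CC)(CC)CC)Cc1c(O)c(C=O)c(OC)cc1O[Si](C(C)C)(C(C)C)C(C)C
F4 | step 7 | 2-(1-hydroxyethyl)-3-methoxy-6-R*-5-(triisopropylsilyloxy)phenol, both carbinol epimers | C=C(C)[C@H](CCC(C)(C)O[Si](CC)(CC)CC)Cc1c(O)c(C(C)O)c(OC)cc1O[Si](C(C)C)(C(C)C)C(C)C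
F5 | step 11 | 2,4-bis(tert-butyldimethylsilyloxy)benzaldehyde | O=Cc1ccc(O[Si](C)(C)C(C)(C)C)cc1O[Si](C)(C)C(C)(C)C
F6 | step 11 | 3-[2,4-bis(tert-butyldimethylsilyloxy)phenyl]-3-hydroxy-1-[2-hydroxy-6-methoxy-3-R*-4-(triisopropylsilyloxy)phenyl]propan-1-one, both carbinol epimers | C=C(C)[C@H](CCC(C)(C)O[Si](CC)(CC)CC)Cc1c(O[Si](C(C)C)(C(C)C)C(C)C)cc(OC)c(C(=O)CC(O)c2ccc(O[Si](C)(C)C(C)(C)C)cc2O[Si](C)(C)C(C)(C)C)c1O
F7 | step 11 | (2R)-2-[2,4-bis(tert-butyldimethylsilyloxy)phenyl]-5-methoxy-8-R*-7-(triisopropylsilyloxy)chroman-4-one | C=C(C)[C@H](CCC(C)(C)O[Si](CC)(CC)CC)Cc1c(O[Si](C(C)C)(C(C)C)C(C)C)cc(OC)c2c1O[C@@H](c1ccc(O[Si](C)(C)C(C)(C)C)cc1O[Si](C)(C)C(C)(C)C)CC2=O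
F8 | step 10 | 2-[2,4-bis(tert-butyldimethylsilyloxy)phenyl]-4,4,5,5-tetramethyl-1,3,2-dioxaborolane | CC1(C)OB(OC1(C)C)c1ccc(O[Si](C)(C)C(C)(C)C)cc1O[Si](C)(C)C(C)(C)C
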